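## The problem

Iridoid numbering is used throughout. C1 carries the coumarin, O2 is the ring oxygen, C3 carries the acyl group, C4 the vinylic methyl, C4a and C7a are the fusion atoms, and C7 carries the secondary methyl. Ring A is the cyclopentane (C4a, C5, C6, C7, C7a) and ring B the dihydropyran (C1, O2, C3, C4, C4a, C7a).

The target joins three units: the cis-fused bicycle, a 4-hydroxy-5-methylcoumarin bonded through its C3 to C1, and an (R)-2-acetoxy-3-methylbutanoyl group on C3. Two awkward bonds result. One is C1–C(coumarin), at a carbon that also bears O2. The other is C3–C(acyl), at the oxygen-bearing carbon of a tetrasubstituted enol ether.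

Ring A holds three contiguous stereocentres (C4a, C7, C7a). The fusion hydrogens are cis, the C7 methyl is trans to C1, and at C1 the coumarin is trans to C7. C4a can steer C7 (trans-diequatorial in a cyclohexanone), the ring fusion can steer C7a once C7a is enolisable inside a bicycle, and C7a can steer C1. The side-chain centre is remote from all of them and has to be bought.

Several groups are fragile. The α-acetoxy ketone epimerises and loses acetate with base. The free enol of the coumarin can open the C1–O2 bond by retro-oxa-Michael reaction. The enol ether is acid-labile. The coumarin lactone does not tolerate hydride or organolithium reagents.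

The feature that opens the molecule is the substitution of ring A. C7a carries C1 and is flanked by the methyl-bearing C7 and by C4a with its three-carbon unit (C4, its methyl, C3). This is the pattern of 2-methyl-5-isopropenylcyclohexanone after the carbonyl carbon has been pushed out of the ring, so carvone can supply all ten carbons and the C4a configuration.

## Retrosynthesis

**Side chain (24 ⇒ 23 ⇒ 19 + 22).** After removal of a benzyl group from the enol oxygen, the bond cut is C3–C(=O). Cutting one bond further out, between the ketone and the acetoxy-bearing carbon, would need an α-oxygenated carbanion or a late asymmetric oxidation next to an enolisable ketone. Cutting at the acyl carbon lets the remote stereocentre arrive intact in acid chloride 22, made from hydroxy acid 20. Stannane 19 is seven carbons smaller and free of the most base-sensitive unit. The forward reaction must be base-free and must work at a tetrasubstituted alkenyl metal. The final hydrogenolysis must spare C3=C4 and C1–O2.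

**C3 nucleophile (19 ⇒ 18 ⇒ 17).** The stannane is traced through ketene acetal phosphate 18 to δ-lactone 17, so that C3 is a lactone carbonyl and C3=C4 comes from its enolate. The neighbouring option, metalation of a C3–H enol ether, needs an alkyllithium that the coumarin lactone would not survive. In 17 the C4 centre is irrelevant, which removes one stereochemical demand from everything before it. The forward steps ask for enolisation at C4 with the coumarin enol masked, and for palladium insertion at a hindered enol phosphate.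

**Coumarin (17 ⇒ 16 ⇒ 13 + 15).** The cut is C1–C3(coumarin), with C1–O2 re-formed in the same event: pseudo-acid 13 (C1 at the aldehyde level, C3 as the acid) condenses with hydroxycoumarin 15. The neighbouring cut at the acyl level was set aside. There a C1 acid C-acylates 15, and O-benzylation and hydride reduction follow. That passes through a doubly activated 4-alkoxy-3-acylcoumarin and a very hindered ketone whose reduction must be face-selective. At the aldehyde level the C1–O2 bond of 16 closes reversibly, so C1 can settle thermodynamically. The precursor 13 is a C10 bicycle without the aromatic part. The forward reaction must give the 1:1 adduct and place the coumarin trans to C7.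

**Redox transposition (13 ⇒ 11 ⇒ 10 ⇒ 9).** Pseudo-acid 13 is one oxidation level above lactone 9, which has C1 as the acyl carbon and C3 as the alcohol. Aminolysis (10), oxidation (11) and reduction make the change. Lactone 9 is chosen as the hub because C7a sits α to its carbonyl inside a cis-fused bicycle. It is the one place where the centre left open by the ring contraction can be equilibrated.

**Ring B oxygen (9 ⇒ 8 ⇒ 6).** The C3–O bond comes from anti-Markovnikov hydration of the isopropenyl group of ester 6, followed by lactonisation. Nothing simpler than hydroboration is needed, and the C4 centre it creates is later erased.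

**Ring A (6 ⇒ 4, key step).** The C7–C7a bond is cut by reversing a 1,2-shift: 6 is the Wolff ring-contraction product of diazoketone 4. Building the 1,2,3-trisubstituted cyclopentane by cyclisation of a chain would require all three centres to be set afresh. A Favorskii contraction of the corresponding α-chloro ketone would open its cyclopropanone toward the wrong carbon. The Wolff shift moves the methyl-bearing carbon with retention and leaves the ester on C7a. The forward step asks only for migration to outrun carbene side reactions.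

**Chiral pool (4 ⇒ 3 ⇒ 2 ⇒ 1; 15 ⇐ 14; 22 ⇐ 20).** The diazo group is placed on the methylene α-carbon of trans-dihydrocarvone 2 by kinetic trifluoroacetylation (3) and deacylative diazo transfer. Ketone 2 comes from (S)-carvone 1 by conjugate reduction. Coumarin 15 comes from acetophenone 14 and a carbonate.

## Roads not taken

**Alternative 1:** cut C4a–C5. The radical precursor is the N-acyloxyphthalimide A1, an α-methyl unsaturated δ-lactone already carrying the benzylated coumarin at C1 and the C7 side chain. It would lose CO2 to a primary C5 radical that adds 5-exo to C4a and gives lactone A2, which is compound 17 with C4 defined.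
- Merits: the ring fusion follows from the geometry of the closure, C7a is never enolisable, and the conditions are mild enough for the coumarin.
- Weak points: A1 must be assembled with C1, C7a and the remote C7 centre all set by acyclic asymmetric chemistry, with the coumarin present from the start.
- Comparison: at C7a this road is cleaner than the chosen one, which needs an equilibration (step 6). Against that the chosen plan takes C4a and C7 from carvone at no cost and brings the coumarin in only at step 11. Both roads share the same endgame from 17.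

**Alternative 2:** cut C4–C4a. The iodide A3 carries a 1-alkoxyallenyl ketone with the complete side chain. It would give a secondary C4a radical that adds to the central allene carbon, and hydrogen transfer would leave C3=C4, giving A4, which is compound 23.
- Merits: the acyl chain and the C1–O2 ether are in place before ring closure, and the road ends one step from the target with no lactone enolate or tin chemistry.
- Weak points: the alkoxyallenyl ketone is a strongly electrophilic, isomerisation-prone unit that must be built on a hindered C1 alkoxide beside an α-acetoxy ketone. C1 must be set by acyclic means. The closure has to control both the fusion at C4a and the site of hydrogen return.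
- Comparison: in endgame length this road is better. The chosen plan sets against it intermediates that are ordinary lactones, phosphates and stannanes, and thermodynamic control of C7a and C1.

**Alternative 3:** cut C4a–C7a and O2–C1. The 2-oxo-3-enoate A5, tethered to an (E)-3-alkenylcoumarin, would undergo an intramolecular oxa-Diels–Alder reaction to the bicyclic ester A6.
- Merits: both rings and three stereocentres form in one step. The (E)-alkene geometry is transcribed stereospecifically into the trans relation of coumarin and C7, a kinetic guarantee that the chosen plan replaces by an equilibrium argument. C3 emerges at the right oxidation level.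
- Weak points: only the C7 methyl directs the facial and endo/exo selectivity. The dienophile is conjugated to an electron-poor heterocycle and is poorly matched to an electron-poor heterodiene. The C3 ester of A6 must still be turned into the α-acetoxy ketone in the presence of the coumarin lactone.
- Comparison: this road reaches the bicyclic core in far fewer steps. The chosen plan sets against it a ring A whose two centres come from the chiral pool and a side chain that enters as an intact enantiopure acyl unit.

Key step: step 4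

## Route

Remark: C4, the methyl-bearing carbon created in step 5, is carried as a mixture of epimers and is left undefined in the SMILES of 7–13, 16 and 17 (as is the lactol carbon of 13); it becomes sp2 in step 13.

Step 1
Reactants: 1 (S)-carvone, (5S)-2-methyl-5-(prop-1-en-2-yl)cyclohex-2-en-1-one
Product: 2 (2S,5S)-2-methyl-5-(prop-1-en-2-yl)cyclohexan-1-one (trans-dihydrocarvone)
Conditions: LiBH(s-Bu)3, THF, −78 °C; 1 M HCl; then NaOMe (cat.), MeOH, rt
Reagents that add atoms: none
Why: Conjugate hydride reduction of the β-monosubstituted enone leaves the isopropenyl group alone; the new C2 centre is set by thermodynamic equilibration, which places methyl and isopropenyl both equatorial (trans), and the minor cis epimer is removed by chromatography.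

Step 2
Reactants: 2 (2S,5S)-2-methyl-5-(prop-1-en-2-yl)cyclohexan-1-one
Product: 3 (3S,6S)-6-methyl-3-(prop-1-en-2-yl)-2-(trifluoroacetyl)cyclohexan-1-one (enolised, C2 undefined)
Conditions: LiN(SiMe3)2, THF, −78 °C; CF3CO2CH2CF3; 5% HCl; used crude
Reagents that add atoms: 2,2,2-trifluoroethyl trifluoroacetate, O=C(OCC(F)(F)F)C(F)(F)F
Why: Kinetic deprotonation at the unsubstituted α-methylene and Claisen-type C-trifluoroacetylation mark that carbon for diazo transfer; the methyl-bearing α-carbon is not deprotonated.

Step 3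
Reactants: 3 (3S,6S)-6-methyl-3-(prop-1-en-2-yl)-2-(trifluoroacetyl)cyclohexan-1-one
Product: 4 (3R,6S)-2-diazo-6-methyl-3-(prop-1-en-2-yl)cyclohexan-1-one
Conditions: MsN3, Et3N, H2O (1 equiv), MeCN, rt
Reagents that add atoms: methanesulfonyl azide, CS(=O)(=O)N=[N+]=[N-]
Why: Deacylative Regitz-type diazo transfer: the diketone enolate adds to the sulfonyl azide and the adduct fragments with loss of the trifluoroacetyl group as its N-sulfonyl amide. The C3 descriptor changes only because the diazo carbon outranks isopropenyl.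

Step 4
Reactants: 4 (3R,6S)-2-diazo-6-methyl-3-(prop-1-en-2-yl)cyclohexan-1-one
Product: 6 methyl (1R,2S,5S)-5-methyl-2-(prop-1-en-2-yl)cyclopentane-1-carboxylate, via cyclopentylidene ketene 5 (not isolated)
Conditions: hν (medium-pressure Hg lamp, Pyrex filter), MeOH, 0 °C
Reagents that add atoms: methanol, CO
Why: Excitation of the diazoketone, held s-cis by the ring, expels N2 with concerted 1,2-shift of C6 (the methyl-bearing carbon, C7 of the target) from the carbonyl carbon to the diazo carbon; this gives ketene 5, methanol adds to it, and the ester enol is protonated at C7a to give 6. The closest known reaction type is the photochemical Wolff rearrangement of cyclic 2-diazoketones with ring contraction. Ring A is not closed by a cyclisation but by contraction, a 1,2-alkyl shift inside the existing six-membered ring, so no exo or endo mode applies. The migrating carbon keeps its configuration and C4a is a spectator, so the trans relation of methyl and isopropenyl set in 2 is carried into 6. The one new stereocentre, C7a, is set by protonation of the ester enol; its two faces differ only in a flanking methyl against a flanking isopropenyl, so protonation anti to isopropenyl, which gives 6, should be favoured only moderately, and the C7a epimer formed alongside is converged in step 6. The selectivity the step needs is migration over 1,2-hydride shift from the allylic C3–H and over carbene insertion; the fixed s-cis geometry, light in place of a metal catalyst, and methanol as solvent to intercept the ketene secure it.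

Step 5
Reactants: 6 methyl (1R,2S,5S)-5-methyl-2-(prop-1-en-2-yl)cyclopentane-1-carboxylate
Product: 8 methyl (1R,2R,5S)-2-(1-hydroxypropan-2-yl)-5-methylcyclopentane-1-carboxylate (both side-chain epimers), via B-alkyl-9-BBN adduct 7 (not isolated)
Conditions: 9-BBN, THF, 0 °C → rt; NaOAc, H2O2, H2O, 0 °C → rt
Reagents that add atoms: hydrogen peroxide, OO
Why: Anti-Markovnikov hydroboration–oxidation; 9-BBN adds to the 1,1-disubstituted alkene and ignores the ester. The new methyl-bearing centre (C4) forms without control and is erased in step 13.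

Step 6
Reactants: 8 methyl (1R,2R,5S)-2-(1-hydroxypropan-2-yl)-5-methylcyclopentane-1-carboxylate
Product: 9 (4aR,7S,7aR)-4,7-dimethylhexahydrocyclopenta[c]pyran-1(3H)-one (C4 epimers)
Conditions: KOt-Bu (0.2 equiv), THF, 50 °C; AcOH
Reagents that add atoms: none
Why: Alkoxide-mediated transesterification closes the δ-lactone, and reversible enolisation at C7a under the same base should funnel both C7a epimers into the cis-fused lactone whose carbonyl is trans to the C7 methyl. This is the preference seen in the base epimerisation of trans-fused to cis-fused nepetalactone, and it sets C7a.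

Step 7
Reactants: 9 (4aR,7S,7aR)-4,7-dimethylhexahydrocyclopenta[c]pyran-1(3H)-one
Product: 10 (1R,2R,5S)-2-(1-hydroxypropan-2-yl)-N-methoxy-N,5-dimethylcyclopentane-1-carboxamide
Conditions: MeNHOMe·HCl, AlMe3, CH2Cl2, 0 °C → rt; aq. KNaC4H4O6
Reagents that add atoms: N,O-dimethylhydroxylamine hydrochloride, CNOC.Cl
Why: Aminolysis by the aluminium amide is the standard opening of lactones to N-methoxy-N-methyl amides; the reagent is not basic enough to enolise C7a.

Step 8
Reactants: 10 (1R,2R,5S)-2-(1-hydroxypropan-2-yl)-N-methoxy-N,5-dimethylcyclopentane-1-carboxamide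
Product: 11 2-{(1S,2R,3S)-2-[methoxy(methyl)carbamoyl]-3-methylcyclopentyl}propanoic acid
Conditions: TEMPO (cat.), PhI(OAc)2, MeCN/H2O, rt
Reagents that add atoms: water, O
Why: Oxoammonium oxidation of the primary alcohol runs through the aldehyde hydrate to the acid and leaves the amide untouched; it is run on fresh 10 to forestall relactonisation.

Step 9
Reactants: 11 2-{(1S,2R,3S)-2-[methoxy(methyl)carbamoyl]-3-methylcyclopentyl}propanoic acid
Product: 13 (4aS,7S,7aR)-1-hydroxy-4,7-dimethylhexahydrocyclopenta[c]pyran-3(1H)-one (pseudo-acid), via open-chain aldehyde acid 12 (not isolated)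
Conditions: i-Bu2AlH (3 equiv), THF, −78 °C; 1 M HCl
Reagents that add atoms: none
Why: The acid is first consumed as an aluminium carboxylate that resists hydride at −78 °C, while the N-methoxy-N-methyl amide is reduced to a chelated hemiaminal that releases the aldehyde only on work-up. The aldehyde acid closes to the cis-fused pseudo-acid, in which C7a stays under the thermodynamic bias of step 6.

Step 10
Reactants: 14 1-(2-hydroxy-6-methylphenyl)ethan-1-one
Product: 15 4-hydroxy-5-methyl-2H-chromen-2-one
Conditions: NaH, (EtO)2CO, toluene, 110 °C; aq. HCl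
Reagents that add atoms: diethyl carbonate, CCOC(=O)OCC
Why: Claisen-type C-ethoxycarbonylation of the ketone enolate and lactonisation onto the phenoxide is the standard route from 2-hydroxyacetophenones to 4-hydroxycoumarins.

Step 11
Reactants: 13 (4aS,7S,7aR)-1-hydroxy-4,7-dimethylhexahydrocyclopenta[c]pyran-3(1H)-one; 15 4-hydroxy-5-methyl-2H-chromen-2-one
Product: 16 (1R,4aS,7S,7aR)-1-(4-hydroxy-5-methyl-2-oxo-2H-chromen-3-yl)-4,7-dimethylhexahydrocyclopenta[c]pyran-3(1H)-one
Conditions: ethylenediammonium diacetate (10 mol %), MeCN, 40 °C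
Reagents that add atoms: none
Why: Knoevenagel-type condensation of the aldehyde form of 13 with the nucleophilic C3 of 15 gives a 3-alkylidenechromane-2,4-dione that the neighbouring carboxylic acid closes by oxa-Michael addition, the course known for pseudo-acids such as 2-formylbenzoic acid with cyclic 1,3-dicarbonyl compounds. The C1–O2 bond forms reversibly, so C1 should settle with the coumarin on the convex face, trans to C7, which is the (1R) configuration.

Step 12
Reactants: 16 (1R,4aS,7S,7aR)-1-(4-hydroxy-5-methyl-2-oxo-2H-chromen-3-yl)-4,7-dimethylhexahydrocyclopenta[c]pyran-3(1H)-one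
Product: 17 (1R,4aS,7S,7aR)-1-[4-(benzyloxy)-5-methyl-2-oxo-2H-chromen-3-yl]-4,7-dimethylhexahydrocyclopenta[c]pyran-3(1H)-one
Conditions: BnOH, PPh3, DIAD, THF, 0 °C → rt
Reagents that add atoms: benzyl alcohol, OCc1ccccc1
Why: Mitsunobu O-alkylation of the acidic enol needs no added base, and C3 is blocked, so oxygen is alkylated. The benzyl ether removes the enol that would open the C1–O2 bond by retro-oxa-Michael reaction in the enolate and palladium steps.

Step 13
Reactants: 17 (1R,4aS,7S,7aR)-1-[4-(benzyloxy)-5-methyl-2-oxo-2H-chromen-3-yl]-4,7-dimethylhexahydrocyclopenta[c]pyran-3(1H)-one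
Product: 18 (1R,4aS,7S,7aR)-1-[4-(benzyloxy)-5-methyl-2-oxo-2H-chromen-3-yl]-4,7-dimethyl-1,4a,5,6,7,7a-hexahydrocyclopenta[c]pyran-3-yl diphenyl phosphate
Conditions: KN(SiMe3)2, (PhO)2P(O)Cl, THF/DMPU, −78 °C
Reagents that add atoms: diphenyl phosphorochloridate, O=P(Cl)(Oc1ccccc1)Oc1ccccc1
Why: Deprotonation of the lactone at C4 in the presence of the chlorophosphate traps the enolate on oxygen as the ketene acetal phosphate. Both C4 epimers converge and C3=C4 is in place.

Step 14
Reactants: 18 (1R,4aS,7S,7aR)-1-[4-(benzyloxy)-5-methyl-2-oxo-2H-chromen-3-yl]-4,7-dimethyl-1,4a,5,6,7,7a-hexahydrocyclopenta[c]pyran-3-yl diphenyl phosphate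
Product: 19 4-(benzyloxy)-3-[(1R,4aS,7S,7aR)-4,7-dimethyl-3-(trimethylstannyl)-1,4a,5,6,7,7a-hexahydrocyclopenta[c]pyran-1-yl]-5-methyl-2H-chromen-2-one
Conditions: Me3SnSnMe3, Pd(PPh3)4 (10 mol %), LiCl, THF, 65 °C
Reagents that add atoms: hexamethylditin, C[Sn](C)(C)[Sn](C)(C)C
Why: Palladium-catalysed stannylation of a lactone-derived ketene acetal phosphate: zerovalent palladium inserts into the C3–O bond, the distannane transmetalates and reductive elimination gives the α-alkoxyalkenyl stannane.

Step 15
Reactants: 20 (2R)-2-hydroxy-3-methylbutanoic acid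
Product: 22 (2R)-1-chloro-3-methyl-1-oxobutan-2-yl acetate, via acetoxy acid 21 (not isolated)
Conditions: AcCl, rt; evaporate; (COCl)2, DMF (cat.), CH2Cl2, 0 °C → rt
Reagents that add atoms: acetyl chloride, CC(Cl)=O; oxalyl chloride, O=C(Cl)C(Cl)=O
Why: O-Acetylation of the α-hydroxy acid is followed by chloride formation through the Vilsmeier-type chloroiminium salt. Without base the α-acyloxy acid chloride does not form a ketene and keeps its configuration.

Step 16
Reactants: 19 4-(benzyloxy)-3-[(1R,4aS,7S,7aR)-4,7-dimethyl-3-(trimethylstannyl)-1,4a,5,6,7,7a-hexahydrocyclopenta[c]pyran-1-yl]-5-methyl-2H-chromen-2-one; 22 (2R)-1-chloro-3-methyl-1-oxobutan-2-yl acetate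
Product: 23 (2R)-1-{(1R,4aS,7S,7aR)-1-[4-(benzyloxy)-5-methyl-2-oxo-2H-chromen-3-yl]-4,7-dimethyl-1,4a,5,6,7,7a-hexahydrocyclopenta[c]pyran-3-yl}-3-methyl-1-oxobutan-2-yl acetate
Conditions: Pd2(dba)3 (5 mol %), P(2-furyl)3 (20 mol %), THF, 50 °C
Reagents that add atoms: none
Why: Stille acylation: zerovalent palladium inserts into the C–Cl bond of 22, the electron-rich α-alkoxyalkenyl stannane transmetalates and reductive elimination gives the α-alkoxy enone, as in the acylation of 1-stannyl glycals. No base is present, so the acetoxy-bearing centre is carried over unchanged.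

Step 17
Reactants: 23 (2R)-1-{(1R,4aS,7S,7aR)-1-[4-(benzyloxy)-5-methyl-2-oxo-2H-chromen-3-yl]-4,7-dimethyl-1,4a,5,6,7,7a-hexahydrocyclopenta[c]pyran-3-yl}-3-methyl-1-oxobutan-2-yl acetate
Product: 24 (2R)-1-[(1R,4aS,7S,7aR)-1-(4-hydroxy-5-methyl-2-oxo-2H-chromen-3-yl)-4,7-dimethyl-1,4a,5,6,7,7a-hexahydrocyclopenta[c]pyran-3-yl]-3-methyl-1-oxobutan-2-yl acetate (CNP0139732.2)
Conditions: H2 (1 atm), 10% Pd/C, EtOAc, rt
Reagents that add atoms: none
Why: Hydrogenolysis of the benzyl ether of a vinylogous acid is fast, while the tetrasubstituted C3=C4 bond, flanked by oxygen and acyl, is slow to hydrogenate. Neutral conditions spare the acetate, its α-centre and the C1–O2 bond.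

## Compound list

1 | (S)-carvone, (5S)-2-methyl-5-(prop-1-en-2-yl)cyclohex-2-en-1-one | CC1=CC[C@@H](CC1=O)C(C)=C | starting material
2 | (2S,5S)-2-methyl-5-(prop-1-en-2-yl)cyclohexan-1-one | C=C(C)[C@H]1CC[C@H](C)C(=O)C1 | intermediate
3 | (3S,6S)-6-methyl-3-(prop-1-en-2-yl)-2-(trifluoroacetyl)cyclohexan-1-one | C=C(C)[C@H]1CC[C@H](C)C(=O)C1C(=O)C(F)(F)F | intermediate
4 | (3R,6S)-2-diazo-6-methyl-3-(prop-1-en-2-yl)cyclohexan-1-one | C=C(C)[C@H]1CC[C@H](C)C(=O)C1=[N+]=[N-] | intermediate
5 | [(2S,5R)-2-methyl-5-(prop-1-en-2-yl)cyclopentylidene]methanone (ketene) | O=C=C1[C@@H](C)CC[C@@H]1C(C)=C | intermediate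
6 | methyl (1R,2S,5S)-5-methyl-2-(prop-1-en-2-yl)cyclopentane-1-carboxylate | COC(=O)[C@@H]1[C@@H](C)CC[C@@H]1C(C)=C | intermediate
7 | methyl (1R,2R,5S)-2-[1-(9-borabicyclo[3.3.1]nonan-9-yl)propan-2-yl]-5-methylcyclopentane-1-carboxylate | COC(=O)[C@@H]1[C@@H](C)CC[C@@H]1C(C)CB1C2CCCC1CCC2 | intermediate
8 | methyl (1R,2R,5S)-2-(1-hydroxypropan-2-yl)-5-methylcyclopentane-1-carboxylate | COC(=O)[C@@H]1[C@@H](C)CC[C@@H]1C(C)CO | intermediate
9 | (4aR,7S,7aR)-4,7-dimethylhexahydrocyclopenta[c]pyran-1(3H)-one | O=C1[C@@H]2[C@@H](C)CC[C@@H]2C(C)CO1 | intermediate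
10 | (1R,2R,5S)-2-(1-hydroxypropan-2-yl)-N-methoxy-N,5-dimethylcyclopentane-1-carboxamide | CON(C)C(=O)[C@@H]1[C@@H](C)CC[C@@H]1C(C)CO | intermediate
11 | 2-{(1S,2R,3S)-2-[methoxy(methyl)carbamoyl]-3-methylcyclopentyl}propanoic acid | CON(C)C(=O)[C@@H]1[C@@H](C)CC[C@@H]1C(C)C(=O)O | intermediate
12 | 2-[(1S,2R,3S)-2-formyl-3-methylcyclopentyl]propanoic acid | O=C[C@@H]1[C@@H](C)CC[C@@H]1C(C)C(=O)O | intermediate
13 | (4aS,7S,7aR)-1-hydroxy-4,7-dimethylhexahydrocyclopenta[c]pyran-3(1H)-one | OC1[C@@H]2[C@@H](C)CC[C@@H]2C(C)C(=O)O1 | intermediate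
14 | 1-(2-hydroxy-6-methylphenyl)ethan-1-one | CC(=O)c1c(C)cccc1O | starting material
15 | 4-hydroxy-5-methyl-2H-chromen-2-one | Cc1cccc2oc(=O)cc(O)c12 | intermediate
16 | (1R,4aS,7S,7aR)-1-(4-hydroxy-5-methyl-2-oxo-2H-chromen-3-yl)-4,7-dimethylhexahydrocyclopenta[c]pyran-3(1H)-one | O=C1C(C)[C@H]2CC[C@H](C)[C@H]2[C@H](c2c(O)c3c(C)cccc3oc2=O)O1 | intermediate
17 | (1R,4aS,7S,7aR)-1-[4-(benzyloxy)-5-methyl-2-oxo-2H-chromen-3-yl]-4,7-dimethylhexahydrocyclopenta[c]pyran-3(1H)-one | O=C1C(C)[C@H]2CC[C@H](C)[C@H]2[C@H](c2c(OCc3ccccc3)c3c(C)cccc3oc2=O)O1 | intermediate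
18 | (1R,4aS,7S,7aR)-1-[4-(benzyloxy)-5-methyl-2-oxo-2H-chromen-3-yl]-4,7-dimethyl-1,4a,5,6,7,7a-hexahydrocyclopenta[c]pyran-3-yl diphenyl phosphate | O=P(Oc1ccccc1)(Oc1ccccc1)OC1=C(C)[C@H]2CC[C@H](C)[C@H]2[C@H](c2c(OCc3ccccc3)c3c(C)cccc3oc2=O)O1 | intermediate
19 | 4-(benzyloxy)-3-[(1R,4aS,7S,7aR)-4,7-dimethyl-3-(trimethylstannyl)-1,4a,5,6,7,7a-hexahydrocyclopenta[c]pyran-1-yl]-5-methyl-2H-chromen-2-one | C[Sn](C)(C)C1=C(C)[C@H]2CC[C@H](C)[C@H]2[C@H](c2c(OCc3ccccc3)c3c(C)cccc3oc2=O)O1 | intermediate
20 | (2R)-2-hydroxy-3-methylbutanoic acid | CC(C)[C@@H](O)C(=O)O | starting material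
21 | (2R)-2-(acetyloxy)-3-methylbutanoic acid | CC(C)[C@@H](OC(C)=O)C(=O)O | intermediate
22 | (2R)-1-chloro-3-methyl-1-oxobutan-2-yl acetate | CC(C)[C@@H](OC(C)=O)C(Cl)=O | intermediate
23 | (2R)-1-{(1R,4aS,7S,7aR)-1-[4-(benzyloxy)-5-methyl-2-oxo-2H-chromen-3-yl]-4,7-dimethyl-1,4a,5,6,7,7a-hexahydrocyclopenta[c]pyran-3-yl}-3-methyl-1-oxobutan-2-yl acetate | CC(=O)O[C@@H](C(=O)C1=C(C)[C@H]2CC[C@H](C)[C@H]2[C@H](c2c(OCc3ccccc3)c3c(C)cccc3oc2=O)O1)C(C)C | intermediate
24 | (2R)-1-[(1R,4aS,7S,7aR)-1-(4-hydroxy-5-methyl-2-oxo-2H-chromen-3-yl)-4,7-dimethyl-1,4a,5,6,7,7a-hexahydrocyclopenta[c]pyran-3-yl]-3-methyl-1-oxobutan-2-yl acetate | CC(=O)O[C@@H](C(=O)C1=C(C)[C@H]2CC[C@H](C)[C@H]2[C@H](c2c(O)c3c(C)cccc3oc2=O)O1)C(C)C | target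

## Step count and least certain steps

Total step count: 17. Longest linear sequence: 15 steps (1–9, 11–14, 16, 17); steps 10 and 15 prepare the two side fragments.

**Step 4 (key step).** The likely loss is a 1,2-hydride shift from the tertiary, allylic C3–H to the carbene centre, which gives a conjugated enone in place of the ring-contracted ester. Weak facial control at C7a is expected by design and is handled in step 6. The fallback replaces the carbene by a cationic 1,2-shift and sets out from 2.
- The kinetic silyl enol ether trimethyl{[(3S,6S)-6-methyl-3-(prop-1-en-2-yl)cyclohex-1-en-1-yl]oxy}silane F1 (LiN(i-Pr)2, Me3SiCl, THF, −78 °C) would be oxidised with PhI(OH)OTs to the α-tosyloxy ketone (3S,6R)-3-methyl-2-oxo-6-(prop-1-en-2-yl)cyclohexyl 4-methylbenzenesulfonate F2.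
- Ketalisation (HC(OMe)3, MeOH, TsOH) gives the dimethyl ketal (3S,6R)-2,2-dimethoxy-3-methyl-6-(prop-1-en-2-yl)cyclohexyl 4-methylbenzenesulfonate F3.
- On warming F3, the methyl-bearing ring carbon should migrate to the tosyloxy-bearing carbon with loss of tosylate, the course taken by trivalent-iodine ring contractions of cyclohexanones in trimethyl orthoformate.
- Aqueous work-up of the orthoester comes back to the route at 6, with both C7a epimers converged by step 6.

**Step 11.** The alkylidene intermediate may be captured by a second molecule of 15 before the carboxylic acid closes, or it may tautomerise toward C7a, because the lactone closure is reversible. The fallback makes the C1–aryl bond at the acyl level and sets out from 11 and 15.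
- 15 is O-benzylated (BnOH, PPh3, DIAD) to 4-(benzyloxy)-5-methyl-2H-chromen-2-one F4.
- F4, lithiated at C3 (LiN(i-Pr)2, THF, −78 °C), is added to the lithium carboxylate of 11 to give the keto acid 2-{(1S,2R,3S)-2-[4-(benzyloxy)-5-methyl-2-oxo-2H-chromene-3-carbonyl]-3-methylcyclopentyl}propanoic acid F5.
- Luche reduction (NaBH4, CeCl3·7H2O, MeOH, −40 °C) should deliver hydride anti to the more hindered C4a branch (1,2-induction from C7a) and give the hydroxy acid 2-{(1S,2R,3S)-2-[(R)-[4-(benzyloxy)-5-methyl-2-oxo-2H-chromen-3-yl](hydroxy)methyl]-3-methylcyclopentyl}propanoic acid F6.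
- F6 lactonises with catalytic TsOH and comes back to the route at 17.

**Step 14.** Oxidative addition into the tetrasubstituted, electron-rich enol phosphate may be slow, and 19 may protodestannylate during isolation. The fallback uses carbonyl addition in place of tin chemistry and sets out from 17 and 22.
- 17 is converted (KN(SiMe3)2, PhNTf2, THF, −78 °C) into the ketene acetal triflate (1R,4aS,7S,7aR)-1-[4-(benzyloxy)-5-methyl-2-oxo-2H-chromen-3-yl]-4,7-dimethyl-1,4a,5,6,7,7a-hexahydrocyclopenta[c]pyran-3-yl trifluoromethanesulfonate F7.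
- 22 is reduced (Bu3SnH, Pd(PPh3)4) to the aldehyde (2R)-3-methyl-1-oxobutan-2-yl acetate F8.
- Nozaki–Hiyama–Kishi coupling of F7 and F8 (CrCl2, NiCl2 cat., DMF) gives the allylic alcohol (2R)-1-{(1R,4aS,7S,7aR)-1-[4-(benzyloxy)-5-methyl-2-oxo-2H-chromen-3-yl]-4,7-dimethyl-1,4a,5,6,7,7a-hexahydrocyclopenta[c]pyran-3-yl}-1-hydroxy-3-methylbutan-2-yl acetate F9.
- F9 is oxidised at once (Dess–Martin oxidation, NaHCO3, CH2Cl2) and comes back to the route at 23.

**Step 16.** Transmetalation from the hindered stannane may be slow, which leaves the acylpalladium chloride time to decarbonylate or the acid chloride time to epimerise through its ketene. The fallback sets out from 19.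
- Iododestannylation (I2, CH2Cl2, 0 °C) gives the alkenyl iodide 4-(benzyloxy)-3-[(1R,4aS,7S,7aR)-3-iodo-4,7-dimethyl-1,4a,5,6,7,7a-hexahydrocyclopenta[c]pyran-1-yl]-5-methyl-2H-chromen-2-one F10.
- F10 is coupled with the aldehyde (2R)-3-methyl-1-oxobutan-2-yl acetate F8 under the same CrCl2/NiCl2 conditions to give the allylic alcohol (2R)-1-{(1R,4aS,7S,7aR)-1-[4-(benzyloxy)-5-methyl-2-oxo-2H-chromen-3-yl]-4,7-dimethyl-1,4a,5,6,7,7a-hexahydrocyclopenta[c]pyran-3-yl}-1-hydroxy-3-methylbutan-2-yl acetate F9.
- Dess–Martin oxidation of F9 comes back to the route at 23.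

## Further compounds

F1 | step 4 | trimethyl{[(3S,6S)-6-methyl-3-(prop-1-en-2-yl)cyclohex-1-en-1-yl]oxy}silane | C=C(C)[C@H]1CC[C@H](C)C(O[Si](C)(C)C)=C1
F2 | step 4 | (3S,6R)-3-methyl-2-oxo-6-(prop-1-en-2-yl)cyclohexyl 4-methylbenzenesulfonate | C=C(C)[C@H]1CC[C@H](C)C(=O)C1OS(=O)(=O)c1ccc(C)cc1
F3 | step 4 | (3S,6R)-2,2-dimethoxy-3-methyl-6-(prop-1-en-2-yl)cyclohexyl 4-methylbenzenesulfonate | C=C(C)[C@H]1CC[C@H](C)C(OC)(OC)C1OS(=O)(=O)c1ccc(C)cc1
F4 | step 11 | 4-(benzyloxy)-5-methyl-2H-chromen-2-one | Cc1cccc2oc(=O)cc(OCc3ccccc3)c12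
F5 | step 11 | 2-{(1S,2R,3S)-2-[4-(benzyloxy)-5-methyl-2-oxo-2H-chromene-3-carbonyl]-3-methylcyclopentyl}propanoic acid | O=C(c1c(OCc2ccccc2)c2c(C)cccc2oc1=O)[C@@H]1[C@@H](C)CC[C@@H]1C(C)C(=O)O
F6 | step 11 | 2-{(1S,2R,3S)-2-[(R)-[4-(benzyloxy)-5-methyl-2-oxo-2H-chromen-3-yl](hydroxy)methyl]-3-methylcyclopentyl}propanoic acid | O[C@@H](c1c(OCc2ccccc2)c2c(C)cccc2oc1=O)[C@@H]1[C@@H](C)CC[C@@H]1C(C)C(=O)O
F7 | step 14 | (1R,4aS,7S,7aR)-1-[4-(benzyloxy)-5-methyl-2-oxo-2H-chromen-3-yl]-4,7-dimethyl-1,4a,5,6,7,7a-hexahydrocyclopenta[c]pyran-3-yl trifluoromethanesulfonate | O=S(=O)(OC1=C(C)[C@H]2CC[C@H](C)[C@H]2[C@H](c2c(OCc3ccccc3)c3c(C)cccc3oc2=O)O1)C(F)(F)F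
F8 | step 14 | (2R)-3-methyl-1-oxobutan-2-yl acetate | CC(C)[C@@H](OC(C)=O)C=O
F9 | step 14 | (2R)-1-{(1R,4aS,7S,7aR)-1-[4-(benzyloxy)-5-methyl-2-oxo-2H-chromen-3-yl]-4,7-dimethyl-1,4a,5,6,7,7a-hexahydrocyclopenta[c]pyran-3-yl}-1-hydroxy-3-methylbutan-2-yl acetate (carbinol epimers) | CC(=O)O[C@@H](C(O)C1=C(C)[C@H]2CC[C@H](C)[C@H]2[C@H](c2c(OCc3ccccc3)c3c(C)cccc3oc2=O)O1)C(C)C
F10 | step 16 | 4-(benzyloxy)-3-[(1R,4aS,7S,7aR)-3-iodo-4,7-dimethyl-1,4a,5,6,7,7a-hexahydrocyclopenta[c]pyran-1-yl]-5-methyl-2H-chromen-2-one | IC1=C(C)[C@H]2CC[C@H](C)[C@H]2[C@H](c2c(OCc3ccccc3)c3c(C)cccc3oc2=O)O1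
A1 | alternative 1 | 1,3-dioxoisoindolin-2-yl (4S)-4-{(2R,3R)-2-[4-(benzyloxy)-5-methyl-2-oxo-2H-chromen-3-yl]-5-methyl-6-oxo-3,6-dihydro-2H-pyran-3-yl}pentanoate | O=C1C(C)=C[C@@H]([C@@H](C)CCC(=O)ON2C(=O)c3ccccc3C2=O)[C@H](c2c(OCc3ccccc3)c3c(C)cccc3oc2=O)O1
A2 | alternative 1 | (1R,4R,4aS,7S,7aR)-1-[4-(benzyloxy)-5-methyl-2-oxo-2H-chromen-3-yl]-4,7-dimethylhexahydrocyclopenta[c]pyran-3(1H)-one | O=C1[C@H](C)[C@H]2CC[C@H](C)[C@H]2[C@H](c2c(OCc3ccccc3)c3c(C)cccc3oc2=O)O1
A3 | alternative 2 | (3R)-5-{(R)-[4-(benzyloxy)-5-methyl-2-oxo-2H-chromen-3-yl][(1S,5S)-2-iodo-5-methylcyclopentyl]methoxy}-2-methyl-4-oxohepta-5,6-dien-3-yl acetate | CC(=O)O[C@@H](C(=O)C(=C=C)O[C@@H](c1c(OCc2ccccc2)c2c(C)cccc2oc1=O)[C@H]1C(I)CC[C@@H]1C)C(C)C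
A4 | alternative 2 | (2R)-1-{(1R,4aS,7S,7aR)-1-[4-(benzyloxy)-5-methyl-2-oxo-2H-chromen-3-yl]-4,7-dimethyl-1,4a,5,6,7,7a-hexahydrocyclopenta[c]pyran-3-yl}-3-methyl-1-oxobutan-2-yl acetate | CC(=O)O[C@@H](C(=O)C1=C(C)[C@H]2CC[C@H](C)[C@H]2[C@H](c2c(OCc3ccccc3)c3c(C)cccc3oc2=O)O1)C(C)C
A5 | alternative 3 | methyl (3E,7S,8E)-9-[4-(benzyloxy)-5-methyl-2-oxo-2H-chromen-3-yl]-3,7-dimethyl-2-oxonona-3,8-dienoate | COC(=O)C(=O)/C(C)=C/CC[C@H](C)/C=C/c1c(OCc2ccccc2)c2c(C)cccc2oc1=O
A6 | alternative 3 | methyl (1R,4aS,7S,7aR)-1-[4-(benzyloxy)-5-methyl-2-oxo-2H-chromen-3-yl]-4,7-dimethyl-1,4a,5,6,7,7a-hexahydrocyclopenta[c]pyran-3-carboxylate | COC(=O)C1=C(C)[C@H]2CC[C@H](C)[C@H]2[C@H](c2c(OCc3ccccc3)c3c(C)cccc3oc2=O)O1
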